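**The currency.** Take the mole of partner as your unit of account: each addition to substrate costs one, so a double product has cost two.

| flask | substrate | partner | temperature | remark | time |
|---|---|---|---|---|---|
| zeta | 0.045 M | 0.228 M | 25 °C | run made earlier |  |
| delta | 0.70 M | 0.228 M | 48 °C | run made earlier |  |
| epsilon | 0.19 M | 0.30 M | 25 °C | run made earlier |  |
| noon | 0.80 M | 0.0800 M | 30 °C |  | 10 h |
| summer | 0.060 M | 0.600 M | 50 °C |  | 10 h |
| dawn | 0.19 M | 0.228 M | 50 °C |  | 10 h |
| spring | 0.30 M | 0.228 M | 65 °C |  | 10 h |

- zeta (time / h: first product / %, substrate / %): 5.00: 57.8, 37.8; 10.0: 76.6, 14.6; 15.0: 84.3, 5.7; 20.0: 84.3, 4.0; 30.0: 84.3, 0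
- delta (time / h: first product / %, substrate / %): 1.33: 28.5, 69.6; 3.00: 29.8, 68.3; 4.00: 29.6, 66.1; 6.00: 30.0, 68.1; 8.00: 28.6, 67.5; 10.0: 26.8, 67.0
- epsilon (time / h: first product / %, substrate / %): 3.00: 46.4, 50.7; 5.00: 59.8, 37.0; 10.0: 77.3, 18.6; 15.0: 84.3, 9.1; 30.0: 88.6, 2.1

(standard deviation of a reading: 1 percentage point)

- amounts and yields of first product count crystals too
- given per volume of solution although it is solid: crystals
- what was read earlier has a scatter of 1 percentage point, one standard deviation
- reactions considered so far: substrate + partner -> other mono adduct; substrate + partner -> first product; crystals <-> first product; partner + first product -> double product; partner + other mono adduct -> double product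

* the flasks by amount of first product, in percent of the substrate charged, highest first, at 10 h (noon / summer / dawn / spring)
* the same order at 3.0 d (noon / summer / dawn / spring)
* the amount of first product, in percent of the substrate charged of the flask you put first, at 10 h
* the amount of first product, in percent of the substrate charged of the flask you put last, at 10 h

**First entry.** At 3.00 h epsilon has consumed 49.3 % of its substrate and shows 46.4 % of first product. That reading gives the first-product share, the first product booked per mole of partner paid to substrate: 94.1 %. I book the remainder to the other mono adduct. The share times partner charged per substrate charged is the ceiling of a flask short of partner, the limiting reagent. For delta this gives 30.7 %, and delta's separate readings stand at 29.8 % at 3.00 h and 30.0 % at 6.00 h.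

**Closing time.** Zeta's substrate decay, pseudo-first-order in substrate with partner in excess, gives a rate constant that puts partner's half-life at noon's substrate charge near 1.02 h even at 25 °C, which is shorter than 10 h. So I expect noon to reach its ceiling, 9.41 %, by 10 h.

**Surplus entry.** Spring's ceiling is 71.5 %. The one listed step that consumes first product also takes partner, so I expect noon and spring to hold their first product once their partner reaches zero. Dawn has a surplus of 0.200 mole of partner per mole of substrate. If every surplus mole took a first product, dawn would keep 74.1 %, which is above spring's ceiling. Summer's surplus is 9.00 moles per mole, which gives it no floor.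

**My reckoning.** I put dawn first and noon last at 10 h, with summer behind spring as a judgement. At 3.0 d I put summer last, behind noon.

**The flasks.** The forecast gave dawn > summer > spring > noon at 10 h and dawn > noon > spring > summer at 3.0 d, with 77 % and 9.3 %: “Summer (double addition) and spring (thermal loss) both land near 45%, so their order is uncertain”. The flasks give dawn > spring > summer > noon and then dawn > spring > noon > summer, with 83.2 % for dawn and 9.41 % for noon.

    substrate + partner → other mono adduct (k = 0.00653 L mol⁻¹ min⁻¹, Ea = 66.0 kJ mol⁻¹)
    substrate + partner → first product (k = 0.106 L mol⁻¹ min⁻¹, Ea = 64.0 kJ mol⁻¹)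
    crystals ⇌ first product, rate k3*(cs3 - [first product]) while solid is left; crystals form when [first product] > cs3 (solubility = 0.0620 M, k = 0.0168 min⁻¹)
    partner + first product → double product (k = 0.00701 L mol⁻¹ min⁻¹, Ea = 92.0 kJ mol⁻¹)
    partner + other mono adduct → double product (k = 0.00219 L mol⁻¹ min⁻¹, Ea = 68.0 kJ mol⁻¹)
    (constants at 50 °C)

**Noon's books.** In noon, dissolved first product has a half-life of 16 d by the path to double product at 0.637 h, long against 10 h. Partner meanwhile goes to first product 17 times as fast as to other mono adduct, and noon's 9.41 % stands at the ceiling of 9.41 %. The neighbour of noon with 2.0 M of substrate has a ceiling of 3.76 % and gives 3.77 %.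

The runs were generated by integration for an exercise, and the scatter is random.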